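**Retrosynthetic overview**
- Last, the C14 tertiary amide is turned into the aldehyde and the C15 silyl ether is removed on the finished bicyclic lactone.
- Key step: in one flask the ten-membered carbocycle closes first by C6–C7 bond formation (an allylchromium from a 2-(halomethyl)enoate adds to the C6 enal of a chain that already carries the C8 ester), then the γ-lactone closes (O6 to C12). C6 and C7 are both set there from C8.
- The chain comes from a C1=C10 Horner–Wadsworth–Emmons coupling of a C1–C6 dialdehyde (reacting only at its saturated CHO) with a C7–C14 phosphonate.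
- The dialdehyde comes from glycol cleavage of a 4-substituted cyclohex-3-ene-1,2-diol; the six-membered ring fixes the C4=C5 geometry.
- The phosphonate comes from a phosphonoacetamide, (R)-benzyl glycidyl ether (C8), (S)-2-methylbutanoic acid and a stannyl–phosphonoacrylate olefination that installs the latent allylmetal.

Assumption: positions are quoted in germacrane numbering (lactone oxygen on C6, acyloxy on C8, CHO = C14, CH2OH = C15), and the SMILES is read as 6R,7R,8R with an (S)-2-methylbutanoate and both ring alkenes E by CIP, i.e. with the ring carbons cis across each double bond.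

**Route**

Step 1
Reactants: 1 methyl 3-oxocyclohex-1-ene-1-carboxylate
Product: 2 methyl 4-acetoxy-3-oxocyclohex-1-ene-1-carboxylate (racemic)
Conditions: Mn(OAc)3·2H2O (3 equiv), benzene, reflux (Dean–Stark)
Reagents that add atoms: Mn(OAc)3 (manganese triacetate), CC(=O)[O-].CC(=O)[O-].CC(=O)[O-].[Mn+3]
Why: α′-acetoxylation of the enone by Mn(OAc)3 (trivalent manganese, via the manganese enolate of the only α′-CH2) puts oxygen on the carbon that becomes C1; the new stereocentre is racemic and is destroyed in step 4.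

Step 2
Reactants: 2 methyl 4-acetoxy-3-oxocyclohex-1-ene-1-carboxylate
Product: 3 4-(hydroxymethyl)cyclohex-3-ene-1,2-diol (racemic cis/trans mixture)
Conditions: i-Bu2AlH (6 equiv), CH2Cl2, −78 → 0 °C; aq KNaC4H4O6
Reagents that add atoms: none
Why: hydride reduction with i-Bu2AlH takes the enone carbonyl 1,2 to the allylic alcohol, the conjugated ester to the primary allylic alcohol and cleaves the acetate, so the vicinal diol for ring cleavage is in place (the diastereomer mixture is of no consequence).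

Step 3
Reactants: 3 4-(hydroxymethyl)cyclohex-3-ene-1,2-diol
Product: 4 4-{[(tert-butyldimethylsilyl)oxy]methyl}cyclohex-3-ene-1,2-diol
Conditions: TBSCl (1.05 equiv), imidazole (2 equiv), DMF, −20 °C
Reagents that add atoms: tert-butyldimethylsilyl chloride (TBSCl), CC(C)(C)[Si](C)(C)Cl
Why: silyl ether formation is selective for the primary hydroxyl over the two secondary ones on steric grounds (kinetic monosilylation at low temperature).

Step 4
Reactants: 4 4-{[(tert-butyldimethylsilyl)oxy]methyl}cyclohex-3-ene-1,2-diol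
Product: 5 (2E)-3-{[(tert-butyldimethylsilyl)oxy]methyl}hex-2-enedial
Conditions: NaIO4 (1.5 equiv), THF–H2O (2:1), 0 °C → rt; used at once
Reagents that add atoms: none
Why: Malaprade glycol cleavage opens the ring between C1 and C6 and, because C3 and C6 were ring atoms on the same side of the C4=C5 bond, gives the enal with the required geometry (CHO cis to the C3 chain) next to a more electrophilic saturated aldehyde.

Step 5
Reactants: 6 diethyl [2-(dimethylamino)-2-oxoethyl]phosphonate; 7 (2R)-2-[(benzyloxy)methyl]oxirane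
Product: 8 diethyl [(2RS,4R)-5-(benzyloxy)-1-(dimethylamino)-4-hydroxy-1-oxopentan-2-yl]phosphonate
Conditions: NaH (1.05 equiv), THF, 0 °C → rt; then 7 (1.2 equiv), reflux; aq NH4Cl
Reagents that add atoms: none
Why: alkylation of the phosphonate-stabilised carbanion by SN2 opening of the terminal epoxide at its CH2 carbon joins C9 to C10 and carries the C8 stereocentre over unchanged from the (R)-glycidyl ether, while the tertiary amide, unlike an ester, cannot lactonise onto the new alkoxide.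

Step 6
Reactants: 8 diethyl [(2RS,4R)-5-(benzyloxy)-1-(dimethylamino)-4-hydroxy-1-oxopentan-2-yl]phosphonate; 9 (2S)-2-methylbutanoic acid
Product: 10 (2R,4RS)-1-(benzyloxy)-4-(diethoxyphosphoryl)-5-(dimethylamino)-5-oxopentan-2-yl (2S)-2-methylbutanoate
Conditions: DCC (1.2 equiv), DMAP (0.1 equiv), CH2Cl2, 0 °C → rt
Reagents that add atoms: none
Why: Steglich esterification acylates the secondary alcohol with retention at C8 and without touching the α-stereocentre of the acid, which brings in the (S)-2-methylbutanoate early.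

Step 7
Reactants: 10 (2R,4RS)-1-(benzyloxy)-4-(diethoxyphosphoryl)-5-(dimethylamino)-5-oxopentan-2-yl (2S)-2-methylbutanoate
Product: 11 (2R,4RS)-4-(diethoxyphosphoryl)-5-(dimethylamino)-1-hydroxy-5-oxopentan-2-yl (2S)-2-methylbutanoate
Conditions: H2 (1 atm), Pd/C (10 wt% Pd on carbon), EtOAc, rt
Reagents that add atoms: none
Why: hydrogenolysis of the benzyl ether over Pd/C is clean because no alkene is present yet, and the neutral medium keeps the secondary ester from migrating to the freed primary hydroxyl.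

Step 8
Reactants: 11 (2R,4RS)-4-(diethoxyphosphoryl)-5-(dimethylamino)-1-hydroxy-5-oxopentan-2-yl (2S)-2-methylbutanoate
Product: 12 (2R,4RS)-4-(diethoxyphosphoryl)-5-(dimethylamino)-1,5-dioxopentan-2-yl (2S)-2-methylbutanoate
Conditions: Dess–Martin periodinane (1.3 equiv), CH2Cl2, 0 °C → rt; used crude
Reagents that add atoms: none
Why: Dess–Martin oxidation gives the α-acyloxy aldehyde under non-basic conditions, so C8 is not epimerised.

Step 9
Reactants: 12 (2R,4RS)-4-(diethoxyphosphoryl)-5-(dimethylamino)-1,5-dioxopentan-2-yl (2S)-2-methylbutanoate; 13 ethyl 2-(diethoxyphosphoryl)prop-2-enoate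
Product: 15 ethyl (2Z,4R,6RS)-6-(diethoxyphosphoryl)-7-(dimethylamino)-4-{[(2S)-2-methylbutanoyl]oxy}-7-oxo-2-[(tributylstannyl)methyl]hept-2-enoate, via lithium stannyl phosphonate 14 (not isolated)
Conditions: Bu3SnH (1.05 equiv), LiN(i-Pr)2 (1.05 equiv), THF, 0 °C; 13 (1.1 equiv), −78 °C; then 12, −78 → 0 °C
Reagents that add atoms: tributyltin hydride (Bu3SnH), CCCC[SnH](CCCC)CCCC
Why: Proposed new method: Bu3SnLi adds 1,4 to the phosphonoacrylate and the phosphonate carbanion 14 so formed olefinates the aldehyde in a Horner–Wadsworth–Emmons step, giving a 2-(stannylmethyl)enoate that is inert to the carbanion chemistry of step 10; the closest known reaction type is the tandem conjugate addition–Horner–Wadsworth–Emmons reaction of 2-phosphonoacrylates with thiolate, alkoxide or carbon nucleophiles, and the alkene geometry is immaterial because the allylmetal of step 11 equilibrates.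

Step 10
Reactants: 15 ethyl (2Z,4R,6RS)-6-(diethoxyphosphoryl)-7-(dimethylamino)-4-{[(2S)-2-methylbutanoyl]oxy}-7-oxo-2-[(tributylstannyl)methyl]hept-2-enoate; 5 (2E)-3-{[(tert-butyldimethylsilyl)oxy]methyl}hex-2-enedial
Product: 16 ethyl (2Z,4R,6E,10E)-10-{[(tert-butyldimethylsilyl)oxy]methyl}-6-(dimethylcarbamoyl)-4-{[(2S)-2-methylbutanoyl]oxy}-12-oxo-2-[(tributylstannyl)methyl]dodeca-2,6,10-trienoate
Conditions: NaH (0.95 equiv), THF, 0 °C; then 5 (1.2 equiv), −40 → 0 °C
Reagents that add atoms: none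
Why: Horner–Wadsworth–Emmons olefination in which the hindered α-substituted phosphonoacetamide anion takes the saturated C1 aldehyde far faster than the β,β-disubstituted enal and gives the favoured (E)-enamide (C2 chain trans to the amide), which is the geometry of the C1=C10 bond of the target.

Step 11
Reactants: 16 ethyl (2Z,4R,6E,10E)-10-{[(tert-butyldimethylsilyl)oxy]methyl}-6-(dimethylcarbamoyl)-4-{[(2S)-2-methylbutanoyl]oxy}-12-oxo-2-[(tributylstannyl)methyl]dodeca-2,6,10-trienoate
Product: 19 (3aR,4R,6E,10E,11aR)-10-{[(tert-butyldimethylsilyl)oxy]methyl}-6-(dimethylcarbamoyl)-3-methylidene-2-oxo-2,3,3a,4,5,8,9,11a-octahydrocyclodeca[b]furan-4-yl (2S)-2-methylbutanoate, via allylic iodide 17 (not isolated), via hydroxy ester 18 (not isolated)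
Conditions: I2 (1.0 equiv), THF, −78 °C; then syringe-pump addition to CrCl2 (10 equiv), THF (2 mM), rt; aq NH4Cl; PPTS (cat.), benzene, 50 °C
Reagents that add atoms: iodine (I2), [I][I] (its atom stays only in 17)
Why: iododestannylation (SE2′) gives the 2-(iodomethyl)enoate, CrCl2 (divalent chromium) converts it into the allylchromium reagent (trivalent chromium) and an intramolecular Nozaki–Hiyama–Kishi-type allylation of the C6 enal closes the ten-membered ring by the C6–C7 bond, the ring-constrained cyclic transition state giving the 6,7-trans relationship and the C8 acyloxy stereocentre (H-8 in the allyl plane to avoid A1,3 strain, attack anti to the C9 chain) fixing C7, after which the C6 hydroxyl lactonises onto the ethyl ester to the trans-fused α-methylene γ-lactone.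

Step 12
Reactants: 19 (3aR,4R,6E,10E,11aR)-10-{[(tert-butyldimethylsilyl)oxy]methyl}-6-(dimethylcarbamoyl)-3-methylidene-2-oxo-2,3,3a,4,5,8,9,11a-octahydrocyclodeca[b]furan-4-yl (2S)-2-methylbutanoate
Product: 21 target CNP0168859.6, via silyl aldehyde 20 (not isolated)
Conditions: Cp2Zr(H)Cl (2.2 equiv), THF, rt, 30 min; then 1 M aq HCl, THF, rt
Reagents that add atoms: none
Why: Cp2Zr(H)Cl reduces the tertiary amide chemoselectively to the aldehyde through a zirconium hemiaminal that survives until work-up (esters and the lactone are not reduced), and the aqueous acid then releases the enal and cleaves the primary silyl ether without touching a stereocentre.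

**Compound list**

1 | methyl 3-oxocyclohex-1-ene-1-carboxylate | COC(=O)C1=CC(=O)CCC1 | starting material
2 | methyl 4-acetoxy-3-oxocyclohex-1-ene-1-carboxylate (racemic) | COC(=O)C1=CC(=O)C(OC(C)=O)CC1 | intermediate
3 | 4-(hydroxymethyl)cyclohex-3-ene-1,2-diol (racemic, cis/trans mixture) | OCC1=CC(O)C(O)CC1 | intermediate
4 | 4-{[(tert-butyldimethylsilyl)oxy]methyl}cyclohex-3-ene-1,2-diol (racemic, cis/trans mixture) | CC(C)(C)[Si](C)(C)OCC1=CC(O)C(O)CC1 | intermediate
5 | (2E)-3-{[(tert-butyldimethylsilyl)oxy]methyl}hex-2-enedial (CHO cis to the CH2CH2CHO chain) | O=C/C=C(/CO[Si](C)(C)C(C)(C)C)CCC=O | intermediate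
6 | diethyl [2-(dimethylamino)-2-oxoethyl]phosphonate | CCOP(=O)(CC(=O)N(C)C)OCC | starting material
7 | (2R)-2-[(benzyloxy)methyl]oxirane ((R)-benzyl glycidyl ether) | C(OCc1ccccc1)[C@H]1CO1 | starting material
8 | diethyl [(2RS,4R)-5-(benzyloxy)-1-(dimethylamino)-4-hydroxy-1-oxopentan-2-yl]phosphonate | CCOP(=O)(OCC)C(C[C@@H](O)COCc1ccccc1)C(=O)N(C)C | intermediate
9 | (2S)-2-methylbutanoic acid | CC[C@H](C)C(=O)O | starting material
10 | (2R,4RS)-1-(benzyloxy)-4-(diethoxyphosphoryl)-5-(dimethylamino)-5-oxopentan-2-yl (2S)-2-methylbutanoate | CCOP(=O)(OCC)C(C[C@@H](OC(=O)[C@@H](C)CC)COCc1ccccc1)C(=O)N(C)C | intermediate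
11 | (2R,4RS)-4-(diethoxyphosphoryl)-5-(dimethylamino)-1-hydroxy-5-oxopentan-2-yl (2S)-2-methylbutanoate | CCOP(=O)(OCC)C(C[C@@H](OC(=O)[C@@H](C)CC)CO)C(=O)N(C)C | intermediate
12 | (2R,4RS)-4-(diethoxyphosphoryl)-5-(dimethylamino)-1,5-dioxopentan-2-yl (2S)-2-methylbutanoate | CCOP(=O)(OCC)C(C[C@@H](OC(=O)[C@@H](C)CC)C=O)C(=O)N(C)C | intermediate
13 | ethyl 2-(diethoxyphosphoryl)prop-2-enoate (triethyl 2-phosphonoacrylate) | CCOC(=O)C(=C)P(=O)(OCC)OCC | starting material
14 | lithium salt of the carbanion of ethyl 2-(diethoxyphosphoryl)-3-(tributylstannyl)propanoate | [Li+].CCOC(=O)[C-](C[Sn](CCCC)(CCCC)CCCC)P(=O)(OCC)OCC | intermediate (not isolated)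
15 | ethyl (2Z,4R,6RS)-6-(diethoxyphosphoryl)-7-(dimethylamino)-4-{[(2S)-2-methylbutanoyl]oxy}-7-oxo-2-[(tributylstannyl)methyl]hept-2-enoate (2Z drawn; the 2E/2Z mixture is used) | CCOP(=O)(OCC)C(C[C@@H](OC(=O)[C@@H](C)CC)/C=C(/C(=O)OCC)C[Sn](CCCC)(CCCC)CCCC)C(=O)N(C)C | intermediate
16 | ethyl (2Z,4R,6E,10E)-10-{[(tert-butyldimethylsilyl)oxy]methyl}-6-(dimethylcarbamoyl)-4-{[(2S)-2-methylbutanoyl]oxy}-12-oxo-2-[(tributylstannyl)methyl]dodeca-2,6,10-trienoate | O=C/C=C(/CO[Si](C)(C)C(C)(C)C)CC/C=C(/C(=O)N(C)C)C[C@@H](OC(=O)[C@@H](C)CC)/C=C(/C(=O)OCC)C[Sn](CCCC)(CCCC)CCCC | intermediate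
17 | ethyl (2Z,4R,6E,10E)-10-{[(tert-butyldimethylsilyl)oxy]methyl}-6-(dimethylcarbamoyl)-2-(iodomethyl)-4-{[(2S)-2-methylbutanoyl]oxy}-12-oxododeca-2,6,10-trienoate | O=C/C=C(/CO[Si](C)(C)C(C)(C)C)CC/C=C(/C(=O)N(C)C)C[C@@H](OC(=O)[C@@H](C)CC)/C=C(/C(=O)OCC)C[I] | intermediate (not isolated)
18 | ethyl 2-[(1S,2R,3E,7E,10R)-4-{[(tert-butyldimethylsilyl)oxy]methyl}-8-(dimethylcarbamoyl)-2-hydroxy-10-{[(2S)-2-methylbutanoyl]oxy}cyclodeca-3,7-dien-1-yl]prop-2-enoate | C=C(C(=O)OCC)[C@H]1[C@H](O)/C=C(/CO[Si](C)(C)C(C)(C)C)CC/C=C(/C(=O)N(C)C)C[C@H]1OC(=O)[C@@H](C)CC | intermediate (not isolated)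
19 | (3aR,4R,6E,10E,11aR)-10-{[(tert-butyldimethylsilyl)oxy]methyl}-6-(dimethylcarbamoyl)-3-methylidene-2-oxo-2,3,3a,4,5,8,9,11a-octahydrocyclodeca[b]furan-4-yl (2S)-2-methylbutanoate | C=C1C(=O)O[C@@H]2/C=C(/CO[Si](C)(C)C(C)(C)C)CC/C=C(/C(=O)N(C)C)C[C@@H](OC(=O)[C@@H](C)CC)[C@@H]12 | intermediate
20 | (3aR,4R,6E,10E,11aR)-10-{[(tert-butyldimethylsilyl)oxy]methyl}-6-formyl-3-methylidene-2-oxo-2,3,3a,4,5,8,9,11a-octahydrocyclodeca[b]furan-4-yl (2S)-2-methylbutanoate | C=C1C(=O)O[C@@H]2/C=C(/CO[Si](C)(C)C(C)(C)C)CC/C=C(/C=O)C[C@@H](OC(=O)[C@@H](C)CC)[C@@H]12 | intermediate (not isolated)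
21 | (3aR,4R,6E,10E,11aR)-6-formyl-10-(hydroxymethyl)-3-methylidene-2-oxo-2,3,3a,4,5,8,9,11a-octahydrocyclodeca[b]furan-4-yl (2S)-2-methylbutanoate (CNP0168859.6) | C=C1C(=O)O[C@@H]2/C=C(/CO)CC/C=C(/C=O)C[C@@H](OC(=O)[C@@H](C)CC)[C@@H]12 | target

**Count and risks**

Total steps: 12. Longest linear sequence: 8 (steps 5 to 12); the other branch is steps 1 to 4 followed by 10 to 12.

The three steps most likely to fail are 9, 11 and 12.

Step 9 may fail because the stannyllithium addition to the phosphonoacrylate is untested and the α-acyloxy aldehyde is sensitive. The fallback replaces tin by an oxygen handle and sets out from 12. The phosphonoacrylate 13 is treated with 4-methoxybenzyl alcohol and a trace of NaH to give ethyl 2-(diethoxyphosphoryl)-3-[(4-methoxybenzyl)oxy]propanoate F1. With LiCl and i-Pr2NEt in MeCN this olefinates 12 to the 4-methoxybenzyl ether enoate F2. F2 is coupled with 5 under the conditions of step 10 to give the acyclic enal F3. DDQ in wet CH2Cl2 frees the allylic alcohol F4, and NBS/Me2S turns it into the allylic bromide F5. CrCl2 under the conditions of step 11 then closes F5 to 18, and the route is rejoined at 19.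

Step 11 may fail by 1,4-loss of the C8 acyloxy group from the allylchromium, by formation of the wrong C7 epimer, by competing acyl transfer from O8 to O6, or by oligomerisation. The fallback sets out from 16 and uses the allylstannane itself as the nucleophile: BF3·OEt2 in CH2Cl2 at −78 °C and 1 mM. This is a Lewis-acid SE2′ addition through an open transition state, with no allylchromium and therefore no elimination channel. It gives 18 directly, which lactonises as before, so the route is rejoined at 19. This fallback makes no compound outside the list (F0).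

Step 12 may fail because Cp2Zr(H)Cl could also attack the exocyclic methylene lactone. The fallback sets out from 19 and protects that group first. Me2NH in THF adds to the methylene group to give the amino lactone F6. Cp2Zr(H)Cl then reduces only the amide, giving the amino aldehyde F7. MeI forms the methiodide F8, and NaHCO3 eliminates trimethylamine to restore the methylene group. This returns the route at 20, which the acid stage of step 12 converts into 21.

**Further compounds**

F1 | step 9 | ethyl 2-(diethoxyphosphoryl)-3-[(4-methoxybenzyl)oxy]propanoate (racemic) | CCOC(=O)C(COCc1ccc(OC)cc1)P(=O)(OCC)OCC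
F2 | step 9 | ethyl (2E,4R,6RS)-6-(diethoxyphosphoryl)-7-(dimethylamino)-2-{[(4-methoxybenzyl)oxy]methyl}-4-{[(2S)-2-methylbutanoyl]oxy}-7-oxohept-2-enoate | CCOP(=O)(OCC)C(C[C@@H](OC(=O)[C@@H](C)CC)/C=C(/C(=O)OCC)COCc1ccc(OC)cc1)C(=O)N(C)C
F3 | step 9 | ethyl (2E,4R,6E,10E)-10-{[(tert-butyldimethylsilyl)oxy]methyl}-6-(dimethylcarbamoyl)-2-{[(4-methoxybenzyl)oxy]methyl}-4-{[(2S)-2-methylbutanoyl]oxy}-12-oxododeca-2,6,10-trienoate | O=C/C=C(/CO[Si](C)(C)C(C)(C)C)CC/C=C(/C(=O)N(C)C)C[C@@H](OC(=O)[C@@H](C)CC)/C=C(/C(=O)OCC)COCc1ccc(OC)cc1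
F4 | step 9 | ethyl (2E,4R,6E,10E)-10-{[(tert-butyldimethylsilyl)oxy]methyl}-6-(dimethylcarbamoyl)-2-(hydroxymethyl)-4-{[(2S)-2-methylbutanoyl]oxy}-12-oxododeca-2,6,10-trienoate | O=C/C=C(/CO[Si](C)(C)C(C)(C)C)CC/C=C(/C(=O)N(C)C)C[C@@H](OC(=O)[C@@H](C)CC)/C=C(/C(=O)OCC)CO
F5 | step 9 | ethyl (2Z,4R,6E,10E)-2-(bromomethyl)-10-{[(tert-butyldimethylsilyl)oxy]methyl}-6-(dimethylcarbamoyl)-4-{[(2S)-2-methylbutanoyl]oxy}-12-oxododeca-2,6,10-trienoate | O=C/C=C(/CO[Si](C)(C)C(C)(C)C)CC/C=C(/C(=O)N(C)C)C[C@@H](OC(=O)[C@@H](C)CC)/C=C(/C(=O)OCC)CBr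
F0 | step 11 | none | none
F6 | step 12 | (3RS,3aR,4R,6E,10E,11aR)-10-{[(tert-butyldimethylsilyl)oxy]methyl}-6-(dimethylcarbamoyl)-3-[(dimethylamino)methyl]-2-oxo-2,3,3a,4,5,8,9,11a-octahydrocyclodeca[b]furan-4-yl (2S)-2-methylbutanoate | CN(C)CC1C(=O)O[C@@H]2/C=C(/CO[Si](C)(C)C(C)(C)C)CC/C=C(/C(=O)N(C)C)C[C@@H](OC(=O)[C@@H](C)CC)[C@@H]12
F7 | step 12 | (3RS,3aR,4R,6E,10E,11aR)-10-{[(tert-butyldimethylsilyl)oxy]methyl}-3-[(dimethylamino)methyl]-6-formyl-2-oxo-2,3,3a,4,5,8,9,11a-octahydrocyclodeca[b]furan-4-yl (2S)-2-methylbutanoate | CN(C)CC1C(=O)O[C@@H]2/C=C(/CO[Si](C)(C)C(C)(C)C)CC/C=C(/C=O)C[C@@H](OC(=O)[C@@H](C)CC)[C@@H]12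
F8 | step 12 | methiodide of F7: [(3RS,3aR,4R,6E,10E,11aR)-10-{[(tert-butyldimethylsilyl)oxy]methyl}-6-formyl-4-{[(2S)-2-methylbutanoyl]oxy}-2-oxo-2,3,3a,4,5,8,9,11a-octahydrocyclodeca[b]furan-3-yl]methyl-trimethylammonium iodide | C[N+](C)(C)CC1C(=O)O[C@@H]2/C=C(/CO[Si](C)(C)C(C)(C)C)CC/C=C(/C=O)C[C@@H](OC(=O)[C@@H](C)CC)[C@@H]12.[I-]
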